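Over 15 d at constant temperature, a closed flask of starting material and protic impurity has to be read ahead, and you have three earlier runs to do it with.

| flask | starting material | protic impurity | remark | time |
|---|---|---|---|---|
| theta | 20 mM | 2 mM | run made earlier |  |
| beta | 20 mM | 8 mM | run made earlier |  |
| eta | 30 mM | 4 mM | run made earlier |  |
| flask | 20 mM | 4.00 mM |  | 15 d |

- theta (time / d: isomer of the product A / %, target / %): 2.50: 3, 76; 5.00: 1, 88; 8.00: 1, 81; 10.0: 0, 83; 12.0: 0, 90; 15.0: 2, 84
- beta (time / d: isomer of the product A / %, target / %): 2.50: 2, 56; 5.00: 3, 66; 8.00: 2, 65; 10.0: 0, 67; 12.0: 3, 63; 15.0: 0, 62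
- eta (time / d: isomer of the product A / %, target / %): 1.25: 5, 54; 2.50: 4, 71; 4.00: 3, 78; 8.00: 1, 83; 15.0: 1, 86

(readings scatter by 2 percentage points)

1. ratio of isomer of the product A to target at 5.0 min
2. ratio of isomer of the product A to target at 15 d
3. which of isomer of the product A and target there is more of at 15 d

- a reading or a percentage of target counts all its forms, free or not

From 5.00 d on, the target readings of the theta and beta runs stop rising, so their means are plateaus: 85.2 % at 2 mM of protic impurity and 64.6 % at 8 mM. Both runs charge 20 mM, so I call the target lost per extra mM of protic impurity the toll, 0.687. It stands below one, so I read it as a race: impurity takes starting material at a rate that goes with [protic impurity], target formation does not, and the comparison drifts as [protic impurity] falls.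

Your flask has the same charge of starting material and 4.00 mM of impurity, so it should stand 6.9 percentage points under the theta plateau, at 78.3 %. Late readings of isomer of the product A, from 8.00 d on in the three runs, average 1.00 %. Over 78.3 % that gives a ratio of 0.0128 at 15 d, with target ahead. For 5.0 min I can give a rough range but no single figure. If the isomer branches off in parallel, the ratio stays near the eta reading, 0.0926 at 1.25 d; if it follows target, the ratio shrinks with time to about 2.57 × 10⁻⁴.

The weak link is the straight line between two plateaus, since a race need not run straight. The eta run reforges it: it held 4 mM of impurity, as your flask does, though with 30 mM of starting material, and from 8.00 d on its target readings fell short of that charge by 4.65 mM. If the shortfall goes with the mM of impurity and not with the charge, the same shortfall from 20 mM leaves 76.8 %, so I commit to 78.3 %, give or take 2 points.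

The forecast gives 0.13 early, 0.012 at the end and target ahead, its early figure being one “which is quite uncertain”.

The flask gives 0.00810 at 5.0 min and 0.0105 at 15 d, with target ahead: 78.9 %, crystals counted, against 0.830 %.

    starting material ⇌ target (K = 4.80, k = 0.190 h⁻¹)
    target ⇌ isomer of the product A (K = 0.700, k = 0.0970 h⁻¹)
    isomer of the product A ⇌ isomer of the product B (K = 2.30, k = 0.0380 h⁻¹)
    isomer of the product B ⇌ starting material (k = 0.140 h⁻¹)
    target ⇌ isomer of the product C (K = 1.60, k = 0.0790 h⁻¹)
    starting material + protic impurity → quenched substrate (k = 22.0 M⁻¹ h⁻¹)
    crystals ⇌ target, rate k7*(cs7 - [target]) while solid is left; crystals form when [target] > cs7 (solubility = 0.240 mM, k = 2.70 h⁻¹)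

The toll gives 57.7 % for the same flask with 10 mM of protic impurity, and that flask ends at 58.2 %. In your flask at the start, the forward turning of starting material into target uses it 2.2 times as fast as the step to quenched substrate, a selectivity factor. At 15.0 d that step still gives protic impurity a half-life of 28 d, longer than the run, and 18 % of its own charge stands.

The data stem from a simulated flask on assumed constants; the scatter is artificial.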